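**Retrosynthetic overview**
- Target ⇐ decarboxylative ring contraction (15 → 14) of a macrocyclic allyl tert-alkyl carbonate: a palladium-mediated O-to-C allyl transfer makes C9–C10 and frees the C12 hydroxyl.
- Macrocyclic carbonate ⇐ CO2 fixation on a tertiary propargylic alcohol, then transcarbonation by the C9 allylic alcohol (this also unveils the C11 methyl ketone); the oxirane is put on this ring by Shi epoxidation of the 3Z alkene.
- C12 ⇐ asymmetric alkynylation of a methyl ketone; acrylate ⇐ aldehyde → alkyne → methoxycarbonylation; C1 ⇐ organocatalytic Michael addition of a dienal to methyl vinyl ketone.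
- Dienal ⇐ Normant carbocupration of propyne (sets 3Z), then conjugate addition to acrolein; E-allylic oxygen at C9 ⇐ SeO2 oxidation of 5-bromo-2-methylpent-2-ene.
- Ring order: 15-membered cyclic carbonate, then the oxirane, then the 14-membered carbocycle by contraction.

Assumption: atoms carry cembrane numbers (C1 bears the acrylate C15–C17, oxirane at C3–C4, alkene C7=C8, ketone C11, carbinol C12); the SMILES is read as 1S,3R,4S,7E,12S with C2 and C5 cis on the oxirane. TBDPS = tert-butyldiphenylsilyl.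

**Step 1**
Reactants: 1 5-bromo-2-methylpent-2-ene
Product: 2 (2E)-5-bromo-2-methylpent-2-en-1-ol
Conditions: SeO2 (0.5 equiv), t-BuOOH (2 equiv), salicylic acid (0.1 equiv), CH2Cl2, 25 °C
Reagents that add atoms: tert-butyl hydroperoxide, CC(C)(C)OO (oxygen relayed through SeO2)
Why: Sharpless SeO2/t-BuOOH allylic oxidation (ene reaction, then 2,3-shift of the allylseleninic acid) hydroxylates only the methyl group trans to the chain of an isopropylidene alkene, which fixes the E geometry of the later C7=C8 bond.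

**Step 2**
Reactants: 2 (2E)-5-bromo-2-methylpent-2-en-1-ol
Product: 3 tert-butyl{[(2E)-5-bromo-2-methylpent-2-en-1-yl]oxy}diphenylsilane
Conditions: TBDPSCl, imidazole, DMF, 0 → 25 °C
Reagents that add atoms: tert-butyl(chloro)diphenylsilane, CC(C)(C)[Si](Cl)(c1ccccc1)c1ccccc1
Why: Routine silyl ether formation; TBDPS is chosen because it survives the Grignard, basic methanol and acidic carbonylation steps and comes off together with the alkynyl silane in step 8.

**Step 3**
Reactants: 3 tert-butyl{[(2E)-5-bromo-2-methylpent-2-en-1-yl]oxy}diphenylsilane; 4 propyne; 5 acrolein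
Product: 10 (4Z,8E)-10-(TBDPS-oxy)-5,9-dimethyldeca-4,8-dienal, via Grignard reagent 6 (not isolated), via alkylcopper 7 (not isolated), via alkenylcopper 8 (not isolated), via silyl enol ether 9 (not isolated)
Conditions: Mg, Et2O, 35 °C; CuBr·SMe2, Et2O–Me2S, −45 °C; propyne, −25 °C; acrolein, Me3SiCl, HMPA, THF, −78 → −30 °C; 1 M HCl, 0 °C
Reagents that add atoms: none
Why: Normant carbocupration adds the alkylcopper syn across propyne with the alkyl group on the internal carbon, so chain and copper are cis, and the Me3SiCl-accelerated conjugate addition of the alkenylcopper to acrolein proceeds with retention to give the 4Z enal after hydrolysis of the silyl enol ether.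

**Step 4**
Reactants: 10 (4Z,8E)-10-(TBDPS-oxy)-5,9-dimethyldeca-4,8-dienal; 11 methyl vinyl ketone
Product: 12 (2S)-2-[(2Z,6E)-8-(TBDPS-oxy)-3,7-dimethylocta-2,6-dien-1-yl]-5-oxohexanal
Conditions: (S)-2-[diphenyl(trimethylsilyloxy)methyl]pyrrolidine (10 mol %), ethyl 3,4-dihydroxybenzoate (20 mol %), neat, 4 °C
Reagents that add atoms: none
Why: Enamine-catalysed asymmetric Michael addition (Hayashi–Jørgensen catalyst, Gellman conditions); the diphenyl(silyloxy)methyl group shields one face of the E-enamine, so methyl vinyl ketone adds to the open face and C1 is formed as S.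

**Step 5**
Reactants: 12 (2S)-2-[(2Z,6E)-8-(TBDPS-oxy)-3,7-dimethylocta-2,6-dien-1-yl]-5-oxohexanal
Product: 13 (5S,7Z,11E)-13-(TBDPS-oxy)-5-ethynyl-8,12-dimethyltrideca-7,11-dien-2-one
Conditions: dimethyl (1-diazo-2-oxopropyl)phosphonate, K2CO3, MeOH, 0 °C
Reagents that add atoms: dimethyl (1-diazo-2-oxopropyl)phosphonate, COP(=O)(OC)C(=[N+]=[N-])C(C)=O
Why: Ohira–Bestmann (Seyferth–Gilbert) homologation converts the aldehyde but not the methyl ketone into the terminal alkyne, and at 0 °C it should outrun epimerisation of C1 and intramolecular aldol closure.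

**Step 6**
Reactants: 13 (5S,7Z,11E)-13-(TBDPS-oxy)-5-ethynyl-8,12-dimethyltrideca-7,11-dien-2-one
Product: 14 methyl (3S,5Z,9E)-11-(TBDPS-oxy)-6,10-dimethyl-2-methylidene-3-(3-oxobutyl)undeca-5,9-dienoate
Conditions: Pd(OAc)2 (1 mol %), 2-(diphenylphosphino)pyridine, MsOH (cat.), CO (30 bar), MeOH, 45 °C
Reagents that add atoms: carbon monoxide, [C-]#[O+]; methanol, CO
Why: Drent-type palladium-catalysed Markovnikov methoxycarbonylation of a terminal alkyne (2-pyridylphosphine ligand, acid co-catalyst) gives the 2-substituted acrylate directly and leaves C1, the trisubstituted alkenes and the ketone alone.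

**Step 7**
Reactants: 14 methyl (3S,5Z,9E)-11-(TBDPS-oxy)-6,10-dimethyl-2-methylidene-3-(3-oxobutyl)undeca-5,9-dienoate; 15 ethynyl(trimethyl)silane
Product: 17 methyl (3S,5Z,9E)-11-(TBDPS-oxy)-3-[(3S)-3-hydroxy-3-methyl-5-(trimethylsilyl)pent-4-yn-1-yl]-6,10-dimethyl-2-methylideneundeca-5,9-dienoate, via alkynylzinc 16 (not isolated)
Conditions: Me2Zn (3 equiv), the appropriate enantiomer of trans-N,N'-bis(3,5-di-tert-butylsalicylidene)-1,2-cyclohexanediamine (20 mol %), toluene, 25 °C; aq. NH4Cl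
Reagents that add atoms: none
Why: Catalytic asymmetric alkynylation of a methyl ketone by an alkynylzinc under a chiral Zn(salen) complex (Cozzi type), with the ligand antipode that directs Re-face attack so that C12 is formed as S; about 85:15 dr is expected for a methyl alkyl ketone and the minor C12 epimer is removed by chromatography.

**Step 8**
Reactants: 17 methyl (3S,5Z,9E)-11-(TBDPS-oxy)-3-[(3S)-3-hydroxy-3-methyl-5-(trimethylsilyl)pent-4-yn-1-yl]-6,10-dimethyl-2-methylideneundeca-5,9-dienoate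
Product: 18 methyl (3S,5Z,9E)-11-hydroxy-3-[(3S)-3-hydroxy-3-methylpent-4-yn-1-yl]-6,10-dimethyl-2-methylideneundeca-5,9-dienoate
Conditions: Bu4NF (3 equiv), AcOH (3 equiv), THF, 25 °C
Reagents that add atoms: none
Why: Fluoride-mediated desilylation cleaves the C–Si and O–Si bonds in one operation, with acetic acid buffering to protect the acrylate.

**Step 9**
Reactants: 18 methyl (3S,5Z,9E)-11-hydroxy-3-[(3S)-3-hydroxy-3-methylpent-4-yn-1-yl]-6,10-dimethyl-2-methylideneundeca-5,9-dienoate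
Product: 20 methyl 2-[(5E,9Z,12S,15S)-15-acetyl-5,9,15-trimethyl-2-oxo-1,3-dioxacyclopentadeca-5,9-dien-12-yl]prop-2-enoate, via alkylidene cyclic carbonate 19 (not isolated)
Conditions: AgOAc (10 mol %), DBU (20 mol %), CO2 (1 MPa), MeCN (2 mM), 25 °C
Reagents that add atoms: carbon dioxide, O=C=O
Why: Silver-catalysed carboxylative 5-exo-dig cyclisation of the tertiary propargylic alcohol with CO2 gives the α-alkylidene cyclic carbonate, which the C9 hydroxyl opens by DBU-catalysed transcarbonation at high dilution; tautomerisation of the released enol to the C11 methyl ketone makes the 15-membered ring closure irreversible.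

**Step 10**
Reactants: 20 methyl 2-[(5E,9Z,12S,15S)-15-acetyl-5,9,15-trimethyl-2-oxo-1,3-dioxacyclopentadeca-5,9-dien-12-yl]prop-2-enoate
Product: 21 methyl 2-[(5E,9S,10R,12S,15S)-15-acetyl-9,10-epoxy-5,9,15-trimethyl-2-oxo-1,3-dioxacyclopentadec-5-en-12-yl]prop-2-enoate
Conditions: D-fructose-derived Shi ketone (30 mol %), Oxone, K2CO3, Bu4NHSO4, MeCN–CH2(OMe)2–aq. Na2B4O7 buffer, 0 °C
Reagents that add atoms: Oxone (potassium peroxymonosulfate, KHSO5), [K+].[O-]S(=O)(=O)OO
Why: Shi asymmetric epoxidation; the dioxirane attacks the electron-rich Z-trisubstituted C3=C4 alkene in preference to the carbonate-deactivated C7=C8 alkene and the acrylate, and the spiro transition state of the D-fructose-derived ketone places oxygen on the face that gives 3R and, by syn addition to the Z alkene, 4S.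

**Step 11**
Reactants: 21 methyl 2-[(5E,9S,10R,12S,15S)-15-acetyl-9,10-epoxy-5,9,15-trimethyl-2-oxo-1,3-dioxacyclopentadec-5-en-12-yl]prop-2-enoate
Product: 22 methyl 2-[(1S,3R,4S,7E,12S)-3,4-epoxy-12-hydroxy-4,8,12-trimethyl-11-oxocyclotetradec-7-en-1-yl]prop-2-enoate (cembrane numbering)
Conditions: Pd2(dba)3·CHCl3 (5 mol %), dppf (12 mol %), THF (2 mM), 40 °C
Reagents that add atoms: none
Why: Proposed new method: zerovalent palladium ionises the allylic C9–O bond of the macrocyclic carbonate, the tertiary alkyl carbonate anion loses CO2, and the resulting tertiary alkoxide, held as counter-ion of the π-allylpalladium cation, is relayed by 1,4-proton transfer into the only possible enolate (C10, because C12 is quaternary), which attacks the less substituted allyl terminus C9 with retention of the E geometry, contracting the 15-membered carbonate to the 14-membered carbocycle and freeing the C12 hydroxyl in a stepwise ionic (not pericyclic) process; the closest known reactions are the Tsuji decarboxylative allylation of allyl enol carbonates and Trost's palladium-catalysed ring contractions of vinyl lactones, but an alkoxide-to-enolate relay from a simple ketone in a macrocyclic ring contraction has not been shown.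

**Compound list**
1 | 5-bromo-2-methylpent-2-ene | CC(C)=CCCBr | starting material
2 | (2E)-5-bromo-2-methylpent-2-en-1-ol | OC/C(C)=C/CCBr | intermediate
3 | tert-butyl{[(2E)-5-bromo-2-methylpent-2-en-1-yl]oxy}diphenylsilane | BrCC/C=C(\C)CO[Si](c1ccccc1)(c1ccccc1)C(C)(C)C | intermediate
4 | propyne | CC#C | starting material
5 | acrolein | C=CC=O | starting material
6 | {(3E)-5-(TBDPS-oxy)-4-methylpent-3-en-1-yl}magnesium bromide | Br[Mg]CC/C=C(\C)CO[Si](c1ccccc1)(c1ccccc1)C(C)(C)C | intermediate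
7 | {(3E)-5-(TBDPS-oxy)-4-methylpent-3-en-1-yl}copper (MgBr2 complex) | [Cu]CC/C=C(\C)CO[Si](c1ccccc1)(c1ccccc1)C(C)(C)C | intermediate
8 | {(1Z,5E)-7-(TBDPS-oxy)-2,6-dimethylhepta-1,5-dien-1-yl}copper | [Cu]/C=C(C)\CC/C=C(\C)CO[Si](c1ccccc1)(c1ccccc1)C(C)(C)C | intermediate
9 | trimethylsilyl enol ether of 10 (enol geometry not defined) | C[Si](C)(C)OC=CC/C=C(C)\CC/C=C(\C)CO[Si](c1ccccc1)(c1ccccc1)C(C)(C)C | intermediate
10 | (4Z,8E)-10-(TBDPS-oxy)-5,9-dimethyldeca-4,8-dienal | O=CCC/C=C(C)\CC/C=C(\C)CO[Si](c1ccccc1)(c1ccccc1)C(C)(C)C | intermediate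
11 | methyl vinyl ketone (but-3-en-2-one) | CC(=O)C=C | starting material
12 | (2S)-2-[(2Z,6E)-8-(TBDPS-oxy)-3,7-dimethylocta-2,6-dien-1-yl]-5-oxohexanal | O=C[C@@H](CCC(C)=O)C/C=C(C)\CC/C=C(\C)CO[Si](c1ccccc1)(c1ccccc1)C(C)(C)C | intermediate
13 | (5S,7Z,11E)-13-(TBDPS-oxy)-5-ethynyl-8,12-dimethyltrideca-7,11-dien-2-one | C#C[C@@H](CCC(C)=O)C/C=C(C)\CC/C=C(\C)CO[Si](c1ccccc1)(c1ccccc1)C(C)(C)C | intermediate
14 | methyl (3S,5Z,9E)-11-(TBDPS-oxy)-6,10-dimethyl-2-methylidene-3-(3-oxobutyl)undeca-5,9-dienoate | C=C(C(=O)OC)[C@@H](CCC(C)=O)C/C=C(C)\CC/C=C(\C)CO[Si](c1ccccc1)(c1ccccc1)C(C)(C)C | intermediate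
15 | ethynyl(trimethyl)silane | C#C[Si](C)(C)C | starting material
16 | methyl[(trimethylsilyl)ethynyl]zinc | C[Zn]C#C[Si](C)(C)C | intermediate
17 | methyl (3S,5Z,9E)-11-(TBDPS-oxy)-3-[(3S)-3-hydroxy-3-methyl-5-(trimethylsilyl)pent-4-yn-1-yl]-6,10-dimethyl-2-methylideneundeca-5,9-dienoate | C=C(C(=O)OC)[C@@H](CC[C@](C)(O)C#C[Si](C)(C)C)C/C=C(C)\CC/C=C(\C)CO[Si](c1ccccc1)(c1ccccc1)C(C)(C)C | intermediate
18 | methyl (3S,5Z,9E)-11-hydroxy-3-[(3S)-3-hydroxy-3-methylpent-4-yn-1-yl]-6,10-dimethyl-2-methylideneundeca-5,9-dienoate | C=C(C(=O)OC)[C@@H](CC[C@](C)(O)C#C)C/C=C(C)\CC/C=C(\C)CO | intermediate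
19 | methyl (3S,5Z,9E)-11-hydroxy-6,10-dimethyl-2-methylidene-3-{2-[(4S)-4-methyl-5-methylidene-2-oxo-1,3-dioxolan-4-yl]ethyl}undeca-5,9-dienoate | C=C(C(=O)OC)[C@@H](CC[C@]1(C)OC(=O)OC1=C)C/C=C(C)\CC/C=C(\C)CO | intermediate
20 | methyl 2-[(5E,9Z,12S,15S)-15-acetyl-5,9,15-trimethyl-2-oxo-1,3-dioxacyclopentadeca-5,9-dien-12-yl]prop-2-enoate | C=C(C(=O)OC)[C@H]1CC[C@@](C)(C(C)=O)OC(=O)OC/C(C)=C/CC/C(C)=C\C1 | intermediate
21 | methyl 2-[(5E,9S,10R,12S,15S)-15-acetyl-9,10-epoxy-5,9,15-trimethyl-2-oxo-1,3-dioxacyclopentadec-5-en-12-yl]prop-2-enoate | C=C(C(=O)OC)[C@H]1CC[C@@](C)(C(C)=O)OC(=O)OC/C(C)=C/CC[C@]2(C)O[C@@H]2C1 | intermediate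
22 | methyl 2-[(1S,3R,4S,7E,12S)-3,4-epoxy-12-hydroxy-4,8,12-trimethyl-11-oxocyclotetradec-7-en-1-yl]prop-2-enoate | C=C(C(=O)OC)[C@H]1CC[C@](C)(O)C(=O)CC/C(C)=C/CC[C@]2(C)O[C@@H]2C1 | target

**Step count and risks**
Total step count: 11. Longest linear sequence: 11 steps (1 → 22). Step 7 is expected to work but with only moderate diastereoselectivity at C12.

Step 11 (new ring contraction; O-allylation, diene formation or oligomers may compete). The fallback uses known chemistry, sets out from 21 and returns at 22. Catalytic NaOMe in MeOH at 0 °C opens the carbonate to the seco hydroxy ketol F7. CBr4/PPh3 in CH2Cl2 at 0 °C converts its allylic alcohol into the allylic bromide F8. Slow addition of F8 to LiN(SiMe3)2 (2.2 equiv) in THF at −78 → 0 °C and 1 mM closes the ring by C10 alkylation of the alkoxide–enolate dianion, a classical intramolecular enolate alkylation.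

Step 9 (15-membered ring closure by transcarbonation; oligomers, or DBU-induced breakdown of the β-oxo carbonate). The fallback sets out from 18 and returns at 20. CDI (1.05 equiv, CH2Cl2, 0 °C) acylates only the primary hydroxyl to give the imidazolylcarbonyl derivative F1. DBU (1 equiv) in MeCN at 60 °C and 2 mM lets the tertiary propargylic hydroxyl displace imidazole and close the macrocyclic propargylic carbonate F2. Carbonate-assisted hydration of its terminal alkyne (Ph3PAuCl/AgSbF6 cat., wet 1,4-dioxane, 25 °C) gives the methyl ketone 20.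

Step 10 (chemo- and face-selectivity of the epoxidation on a flexible macrocycle). The fallback moves the epoxidation to an acyclic intermediate; it sets out from 18 and returns at 21. Ac2O/pyridine (0 °C) gives the primary allylic acetate F3, whose acetoxy group deactivates the C7=C8 alkene as in geranyl acetate. Shi epoxidation under the step 10 conditions gives the epoxy acetate F4. K2CO3 (0.2 equiv) in MeOH at 0 °C gives the epoxy diol F5. The step 9 conditions (AgOAc, DBU, CO2, 2 mM) close the ring through the epoxy alkylidene cyclic carbonate F6 to 21.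

**Further compounds**
F1 | step 9 | methyl (3S,5Z,9E)-3-[(3S)-3-hydroxy-3-methylpent-4-yn-1-yl]-11-[(1H-imidazol-1-ylcarbonyl)oxy]-6,10-dimethyl-2-methylideneundeca-5,9-dienoate | C=C(C(=O)OC)[C@@H](CC[C@](C)(O)C#C)C/C=C(C)\CC/C=C(\C)COC(=O)n1ccnc1
F2 | step 9 | methyl 2-[(5E,9Z,12S,15S)-15-ethynyl-5,9,15-trimethyl-2-oxo-1,3-dioxacyclopentadeca-5,9-dien-12-yl]prop-2-enoate | C=C(C(=O)OC)[C@H]1CC[C@@](C)(C#C)OC(=O)OC/C(C)=C/CC/C(C)=C\C1
F3 | step 10 | methyl (3S,5Z,9E)-11-acetoxy-3-[(3S)-3-hydroxy-3-methylpent-4-yn-1-yl]-6,10-dimethyl-2-methylideneundeca-5,9-dienoate | C=C(C(=O)OC)[C@@H](CC[C@](C)(O)C#C)C/C=C(C)\CC/C=C(\C)COC(C)=O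
F4 | step 10 | methyl (3S,6S)-3-{[(2R,3S)-3-[(3E)-5-acetoxy-4-methylpent-3-en-1-yl]-3-methyloxiran-2-yl]methyl}-6-hydroxy-6-methyl-2-methylideneoct-7-ynoate | C=C(C(=O)OC)[C@@H](CC[C@](C)(O)C#C)C[C@H]1O[C@@]1(C)CC/C=C(\C)COC(C)=O
F5 | step 10 | methyl (3S,6S)-6-hydroxy-3-{[(2R,3S)-3-[(3E)-5-hydroxy-4-methylpent-3-en-1-yl]-3-methyloxiran-2-yl]methyl}-6-methyl-2-methylideneoct-7-ynoate | C=C(C(=O)OC)[C@@H](CC[C@](C)(O)C#C)C[C@H]1O[C@@]1(C)CC/C=C(\C)CO
F6 | step 10 | methyl (3S)-3-{[(2R,3S)-3-[(3E)-5-hydroxy-4-methylpent-3-en-1-yl]-3-methyloxiran-2-yl]methyl}-2-methylidene-5-[(4S)-4-methyl-5-methylidene-2-oxo-1,3-dioxolan-4-yl]pentanoate | C=C(C(=O)OC)[C@@H](CC[C@]1(C)OC(=O)OC1=C)C[C@H]2O[C@@]2(C)CC/C=C(\C)CO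
F7 | step 11 | methyl (3S,6S)-6-hydroxy-3-{[(2R,3S)-3-[(3E)-5-hydroxy-4-methylpent-3-en-1-yl]-3-methyloxiran-2-yl]methyl}-6-methyl-2-methylidene-7-oxooctanoate | C=C(C(=O)OC)[C@@H](CC[C@](C)(O)C(C)=O)C[C@H]1O[C@@]1(C)CC/C=C(\C)CO
F8 | step 11 | methyl (3S,6S)-3-{[(2R,3S)-3-[(3E)-5-bromo-4-methylpent-3-en-1-yl]-3-methyloxiran-2-yl]methyl}-6-hydroxy-6-methyl-2-methylidene-7-oxooctanoate | C=C(C(=O)OC)[C@@H](CC[C@](C)(O)C(C)=O)C[C@H]1O[C@@]1(C)CC/C=C(\C)CBr
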